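(The numbers are assumed; no experiment stands behind them.)

- Freeze [incoming ligand] at its mean level over the run, and reckon the starting complex as a pseudo-first-order decay.

| flask | starting complex | incoming ligand | time |
|---|---|---|---|
| Sunday's | 0.40 M | 1.20 M | 15 s |
| Tuesday's | 0.40 M | 1.80 M | 15 s |

    starting complex + incoming ligand ⇌ leaving ligand + complex with one exchanged (K1 = 0.21, k1 = 0.0373 /M/s)
    complex with one exchanged + incoming ligand ⇌ leaving ligand + complex with two exchanged (K2 = 0.702, k2 = 0.0245 /M/s)
    leaving ligand + starting complex ⇌ idle adduct, settled at all times (K3 = 0.85 /M)
    leaving ligand → by-product carried off (k4 = 0.654 /s)
    crystals ⇌ leaving ligand, rate k5*(cs5 - [leaving ligand]) while solid is left; crystals form when [leaving ligand] > cs5 (cs5 = 0.26 M, k5 = 11.2 /s)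

- what is said of leaving ligand includes idle adduct and crystals
- crystals is a solid; its amount is given per volume of the solution
- run time (Sunday's): 15 s

- part of the starting complex that has reacted at the end, Sunday's
- part of the starting complex that has reacted at the end, Tuesday's
- what raising the concentration of incoming ligand from its lowest to its highest value here does to the part of the starting complex that has reacted (changes below 5 percentage points count as none) (it falls / it rises / no change)

- Take the main step by itself, with [incoming ligand] held at its charge. The part reacted is then 48.9% in Sunday's flask and 63.5% in Tuesday's.
- Add the consumption of incoming ligand by step one. Take off half of what that step uses, which gives mean levels of 1.10 M on Sunday and 1.67 M on Tuesday.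
- Divide ln(2) by the step-one rate constant times that mean level. This gives 16.9 s for Sunday's flask and 11.1 s for Tuesday's, the working half-life of the starting complex.
- Run the clock on these half-lives. The part reacted falls to 46.0% on Sunday and 60.8% on Tuesday, a rise of 15 percentage points.
- Add the drain. Free leaving ligand has a half-life of 1.1 s by step four alone, far shorter than 11.1 s, so set [leaving ligand] to its rate of making over the drain constant. At the start of Tuesday's flask that is 0.0411 M, below the solubility of 0.26 M, so expect no crystals.
- Add the idle adduct. At that level it holds about 3.49% of the starting complex in Tuesday's flask.
- Add the falling back of step one. With [leaving ligand] set by the drain, the back rate over the forward rate of step one reduces to the step-one rate constant times [complex with one exchanged], over the step-one equilibrium constant times the drain constant. That is about 6.60% at the end of Tuesday's flask, so treat my figures as a point or two high.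
- Compare the forecast, which gives 43% and 57%, lower than my figures, and says it rises, on the grounds of “the starting complex decaying at a near pseudo-first-order rate”.
- Read the result: 44.9% on Sunday and 58.5% on Tuesday. As for the part reacted, it rises by 14 points when [incoming ligand] goes from 1.20 M to 1.80 M, and my figures stand 1.1 points and 2.3 points high.
- Set the times side by side. In Tuesday's flask at 7.63 s, the half-life of the starting complex by the forward rate of step one alone is 11 s, beside the working 11.1 s, and ten times the 1.1 s of free leaving ligand. At 15.0 s [leaving ligand] reads 0.0242 M, less than the solubility, with crystals at 0 M. In the neighbour flask with 1.0 M of starting complex, the mean level drops to 1.48 M and the working half-life becomes 12.5 s, which gives 56.4%, and that flask reads 52.4%.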